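**Plan**
The retrosynthesis first cuts the depside ester C–O bond between the ring A carbonyl and O-4 of the pentyl-bearing ring B, then the ring A bonds C1–C2 and C5–C6.
Ring A is a benzoate with the carboxyl on C1, oxygen on C2 and C4, and the side chain on C6. This pattern maps onto a 1,1,3-trioxygenated butadiene (C2–C5) and a 2-ynoate (C1 and C6) that carries the 2-oxopentyl chain as its dioxolane.
Forward: the ynoate (four steps from ethyl 3-oxohexanoate) and the diene (two steps) combine in a Diels–Alder/aromatisation that forms ring A, the only ring made; ring B is bought as olivetolic acid.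
Then O-methylation, debenzylation, esterification onto O-4 of benzyl olivetolate, ketal hydrolysis and a final hydrogenolysis follow.
The target has no stereocentre; only regiochemistry must be controlled, by diene polarisation in the cycloaddition and by the chelated 2-hydroxyl of ring B in the esterification.

Key step: step 7

Remark: olivetolic acid and 1,1-dimethoxyethene are assumed to be purchasable.

**Route**

Step 1
Reactants: 1 ethyl 3-oxohexanoate
Product: 2 ethyl 2-(2-propyl-1,3-dioxolan-2-yl)acetate
Conditions: HOCH2CH2OH, p-TsOH·H2O (cat.), toluene, reflux, Dean–Stark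
Reagents that add atoms: ethylene glycol, OCCO
Why: Acid-catalysed ketalisation of a β-keto ester with azeotropic removal of water is standard, and it masks the ketone that would otherwise make the later propargylic CH2 prone to allene formation and the benzoic acid prone to lactol or isocoumarin formation.

Step 2
Reactants: 2 ethyl 2-(2-propyl-1,3-dioxolan-2-yl)acetate
Product: 3 2-(2-propyl-1,3-dioxolan-2-yl)acetaldehyde
Conditions: i-Bu2AlH, CH2Cl2, −78 °C; MeOH, then aq. potassium sodium tartrate
Reagents that add atoms: none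
Why: Partial ester reduction with i-Bu2AlH at low temperature should stop at the aldehyde, because the tetrahedral aluminium hemiacetal, here also chelated by a dioxolane oxygen, collapses only on work-up.

Step 3
Reactants: 3 2-(2-propyl-1,3-dioxolan-2-yl)acetaldehyde
Product: 4 2-(prop-2-yn-1-yl)-2-propyl-1,3-dioxolane
Conditions: dimethyl (1-diazo-2-oxopropyl)phosphonate, K2CO3, MeOH, 0 to 23 °C
Reagents that add atoms: dimethyl (1-diazo-2-oxopropyl)phosphonate, CC(=O)C(=[N+]=[N-])P(=O)(OC)OC
Why: Seyferth–Gilbert homologation with the Ohira–Bestmann reagent turns an aldehyde into the terminal alkyne through a diazoalkene and 1,2-hydrogen shift of the alkylidene carbene under mild carbonate conditions.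

Step 4
Reactants: 4 2-(prop-2-yn-1-yl)-2-propyl-1,3-dioxolane; 5 benzyl chloroformate
Product: 7 benzyl 4-(2-propyl-1,3-dioxolan-2-yl)but-2-ynoate, via lithium acetylide 6 (not isolated)
Conditions: n-BuLi, THF, −78 °C; then 5, −78 to 0 °C
Reagents that add atoms: none
Why: The terminal alkyne C–H is far more acidic than the propargylic CH2, and C-acylation of a lithium acetylide with a chloroformate at low temperature is the standard entry to 2-ynoates.

Step 5
Reactants: 8 1,1-dimethoxyethene
Product: 9 4,4-dimethoxybut-3-en-2-one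
Conditions: AcCl, Et3N, Et2O, 0 to 23 °C
Reagents that add atoms: acetyl chloride, CC(=O)Cl
Why: A ketene acetal is a carbon nucleophile that an acid chloride acylates at its β-carbon, the amine taking up the hydrogen chloride to leave the push-pull enone.

Step 6
Reactants: 9 4,4-dimethoxybut-3-en-2-one
Product: 10 1,1-dimethoxy-3-(trimethylsilyloxy)buta-1,3-diene
Conditions: Me3SiCl, Et3N, ZnCl2 (cat.), toluene, 40 °C; distilled and used at once
Reagents that add atoms: chlorotrimethylsilane, C[Si](C)(C)Cl
Why: Soft enolisation and O-silylation of the methyl ketone, the only enolisable position, is the usual way to make 2-silyloxy dienes from vinylogous esters.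

Step 7
Reactants: 7 benzyl 4-(2-propyl-1,3-dioxolan-2-yl)but-2-ynoate; 10 1,1-dimethoxy-3-(trimethylsilyloxy)buta-1,3-diene
Product: 13 benzyl 4-hydroxy-2-methoxy-6-[(2-propyl-1,3-dioxolan-2-yl)methyl]benzoate, via cyclohexadiene cycloadduct 11 (not isolated), via aryl trimethylsilyl ether 12 (not isolated)
Conditions: neat, 10 (3 equiv), 110 °C, sealed tube, argon; then K2CO3 (cat.), MeOH, 0 °C
Reagents that add atoms: none
Why: A thermal, normal-electron-demand, asynchronous Diels–Alder reaction joins the nucleophilic CH2 terminus of diene 10 to the β-carbon of ynoate 7 (ring A bond C5–C6) and the ketene acetal carbon to the α-carbon (bond C1–C2), closing the six-membered carbocycle of ring A by intermolecular [4+2] cycloaddition to give the 1,4-cyclohexadiene 11. Adduct 11 has a ketal carbon across the ring from a CH2 group, so 1,4-elimination of methanol should aromatise it to the silyl ether 12, and mild methanolysis then releases phenol 13. The closest known reaction type is the cycloaddition–aromatisation of 1,1-dialkoxy-3-silyloxybutadienes with 3-alkylpropiolates, which gives 6-alkyl-β-resorcylate 2-methyl ethers. No stereocentre is formed; the selectivity needed is regiochemical, and it is secured by the match of the largest HOMO coefficient of the diene (unsubstituted terminus) with the largest LUMO coefficient of the ynoate (β-carbon), which puts the side chain ortho to the ester and the methoxy group on the other flank. Because β-alkyl ynoates are slow dienophiles and the liberated methanol consumes some diene, the reaction is run neat with excess diene; the absence of base keeps the propargylic CH2 from drifting to the allenoate, and dioxolane and benzyl ester are inert to neutral heating.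

Step 8
Reactants: 13 benzyl 4-hydroxy-2-methoxy-6-[(2-propyl-1,3-dioxolan-2-yl)methyl]benzoate
Product: 14 benzyl 2,4-dimethoxy-6-[(2-propyl-1,3-dioxolan-2-yl)methyl]benzoate
Conditions: MeI, K2CO3, acetone, 50 °C
Reagents that add atoms: iodomethane, CI
Why: Williamson methylation of the unhindered para-phenol under weak-base conditions should leave the crowded benzyl ester and the ketal untouched.

Step 9
Reactants: 14 benzyl 2,4-dimethoxy-6-[(2-propyl-1,3-dioxolan-2-yl)methyl]benzoate
Product: 15 2,4-dimethoxy-6-[(2-propyl-1,3-dioxolan-2-yl)methyl]benzoic acid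
Conditions: H2 (1 atm), 10% Pd/C, EtOAc, 23 °C
Reagents that add atoms: none
Why: Hydrogenolysis of the benzyl ester frees the di-ortho-substituted acid, which would resist saponification, under neutral conditions that spare the dioxolane.

Step 10
Reactants: 16 olivetolic acid (2,4-dihydroxy-6-pentylbenzoic acid)
Product: 17 benzyl 2,4-dihydroxy-6-pentylbenzoate
Conditions: BnBr, KHCO3, DMF, 23 °C
Reagents that add atoms: benzyl bromide, BrCc1ccccc1
Why: Hydrogen carbonate deprotonates only the carboxylic acid, so SN2 alkylation should give the benzyl ester with both phenols free, at a temperature below that at which β-resorcylic acids decarboxylate.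

Step 11
Reactants: 15 2,4-dimethoxy-6-[(2-propyl-1,3-dioxolan-2-yl)methyl]benzoic acid; 17 benzyl 2,4-dihydroxy-6-pentylbenzoate
Product: 18 benzyl 4-({2,4-dimethoxy-6-[(2-propyl-1,3-dioxolan-2-yl)methyl]benzoyl}oxy)-2-hydroxy-6-pentylbenzoate
Conditions: DCC, DMAP (cat.), CH2Cl2, 0 to 23 °C
Reagents that add atoms: none
Why: Steglich esterification (carbodiimide activation with DMAP acyl transfer) forms aryl esters without acid, so the ketal should survive, and the 4-hydroxyl of 17 should react selectively because the 2-hydroxyl is hydrogen-bonded to the neighbouring ester carbonyl.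

Step 12
Reactants: 18 benzyl 4-({2,4-dimethoxy-6-[(2-propyl-1,3-dioxolan-2-yl)methyl]benzoyl}oxy)-2-hydroxy-6-pentylbenzoate
Product: 19 benzyl 4-{[2,4-dimethoxy-6-(2-oxopentyl)benzoyl]oxy}-2-hydroxy-6-pentylbenzoate
Conditions: 0.5 M HCl (aq), THF, 23 °C
Reagents that add atoms: water, O
Why: Dilute aqueous acid hydrolyses a dialkyl ketone dioxolane at ambient temperature while hindered aryl and benzyl esters are stable, and the mild, short exposure limits enol-lactonisation of the freed ketone onto the adjacent aryl ester.

Step 13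
Reactants: 19 benzyl 4-{[2,4-dimethoxy-6-(2-oxopentyl)benzoyl]oxy}-2-hydroxy-6-pentylbenzoate
Product: 20 4-{[2,4-dimethoxy-6-(2-oxopentyl)benzoyl]oxy}-2-hydroxy-6-pentylbenzoic acid (target)
Conditions: H2 (1 atm), 10% Pd/C, EtOAc, 23 °C
Reagents that add atoms: none
Why: Neutral hydrogenolysis cleaves only the O–benzyl bond and should leave the depside ester, the dialkyl ketone and the aryl ethers intact, as is usual for the closing step of depside syntheses.

**Compound list**
1 | ethyl 3-oxohexanoate | CCCC(=O)CC(=O)OCC | starting material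
2 | ethyl 2-(2-propyl-1,3-dioxolan-2-yl)acetate | CCCC1(CC(=O)OCC)OCCO1 | intermediate
3 | 2-(2-propyl-1,3-dioxolan-2-yl)acetaldehyde | CCCC1(CC=O)OCCO1 | intermediate
4 | 2-(prop-2-yn-1-yl)-2-propyl-1,3-dioxolane | CCCC1(CC#C)OCCO1 | intermediate
5 | benzyl chloroformate | O=C(Cl)OCc1ccccc1 | starting material
6 | lithium 3-(2-propyl-1,3-dioxolan-2-yl)prop-1-yn-1-ide (lithium acetylide of 4, formed in the flask) | CCCC1(CC#[C-])OCCO1.[Li+] | intermediate
7 | benzyl 4-(2-propyl-1,3-dioxolan-2-yl)but-2-ynoate | CCCC1(CC#CC(=O)OCc2ccccc2)OCCO1 | intermediate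
8 | 1,1-dimethoxyethene | C=C(OC)OC | starting material
9 | 4,4-dimethoxybut-3-en-2-one | CC(=O)C=C(OC)OC | intermediate
10 | 1,1-dimethoxy-3-(trimethylsilyloxy)buta-1,3-diene | C=C(O[Si](C)(C)C)C=C(OC)OC | intermediate
11 | benzyl 6,6-dimethoxy-2-[(2-propyl-1,3-dioxolan-2-yl)methyl]-4-(trimethylsilyloxy)cyclohexa-1,4-diene-1-carboxylate (cycloadduct, formed in the flask) | CCCC1(CC2=C(C(=O)OCc3ccccc3)C(OC)(OC)C=C(O[Si](C)(C)C)C2)OCCO1 | intermediate
12 | benzyl 2-methoxy-6-[(2-propyl-1,3-dioxolan-2-yl)methyl]-4-(trimethylsilyloxy)benzoate (formed in the flask) | CCCC1(Cc2cc(O[Si](C)(C)C)cc(OC)c2C(=O)OCc2ccccc2)OCCO1 | intermediate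
13 | benzyl 4-hydroxy-2-methoxy-6-[(2-propyl-1,3-dioxolan-2-yl)methyl]benzoate | CCCC1(Cc2cc(O)cc(OC)c2C(=O)OCc2ccccc2)OCCO1 | intermediate
14 | benzyl 2,4-dimethoxy-6-[(2-propyl-1,3-dioxolan-2-yl)methyl]benzoate | CCCC1(Cc2cc(OC)cc(OC)c2C(=O)OCc2ccccc2)OCCO1 | intermediate
15 | 2,4-dimethoxy-6-[(2-propyl-1,3-dioxolan-2-yl)methyl]benzoic acid | CCCC1(Cc2cc(OC)cc(OC)c2C(=O)O)OCCO1 | intermediate
16 | olivetolic acid (2,4-dihydroxy-6-pentylbenzoic acid) | CCCCCc1cc(O)cc(O)c1C(=O)O | starting material
17 | benzyl 2,4-dihydroxy-6-pentylbenzoate | CCCCCc1cc(O)cc(O)c1C(=O)OCc1ccccc1 | intermediate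
18 | benzyl 4-({2,4-dimethoxy-6-[(2-propyl-1,3-dioxolan-2-yl)methyl]benzoyl}oxy)-2-hydroxy-6-pentylbenzoate | CCCCCc1cc(OC(=O)c2c(CC3(CCC)OCCO3)cc(OC)cc2OC)cc(O)c1C(=O)OCc1ccccc1 | intermediate
19 | benzyl 4-{[2,4-dimethoxy-6-(2-oxopentyl)benzoyl]oxy}-2-hydroxy-6-pentylbenzoate | CCCCCc1cc(OC(=O)c2c(CC(=O)CCC)cc(OC)cc2OC)cc(O)c1C(=O)OCc1ccccc1 | intermediate
20 | 4-{[2,4-dimethoxy-6-(2-oxopentyl)benzoyl]oxy}-2-hydroxy-6-pentylbenzoic acid | CCCCCc1cc(OC(=O)c2c(CC(=O)CCC)cc(OC)cc2OC)cc(O)c1C(=O)O | target

**Count**
Total steps: 13. Longest linear sequence: 10 steps (steps 1, 2, 3, 4, 7, 8, 9, 11, 12, 13, from ethyl 3-oxohexanoate).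

**Steps most likely to fail, with fallbacks**

First, step 7. The β-alkyl ynoate may add too slowly, so that thermal oligomerisation of the ketene acetal diene, its consumption by liberated methanol and prototropic drift of the ynoate outrun the cycloaddition. The fallback keeps the same ring construction but raises the dienophile to the aldehyde oxidation level.
- It sets out from alkyne 4, which is lithiated (n-BuLi, THF, −78 °C) and quenched with DMF to give 4-(2-propyl-1,3-dioxolan-2-yl)but-2-ynal F1.
- This far more electron-poor dienophile should combine with diene 10 in toluene between 23 and 60 °C to give the cycloadduct 6,6-dimethoxy-2-[(2-propyl-1,3-dioxolan-2-yl)methyl]-4-(trimethylsilyloxy)cyclohexa-1,4-diene-1-carbaldehyde F2.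
- F2 should lose methanol to give 2-methoxy-6-[(2-propyl-1,3-dioxolan-2-yl)methyl]-4-(trimethylsilyloxy)benzaldehyde F3, which is methanolysed (K2CO3 cat., MeOH) to 4-hydroxy-2-methoxy-6-[(2-propyl-1,3-dioxolan-2-yl)methyl]benzaldehyde F4.
- Methylation (MeI, K2CO3, acetone) gives 2,4-dimethoxy-6-[(2-propyl-1,3-dioxolan-2-yl)methyl]benzaldehyde F5.
- Pinnick oxidation (NaClO2, NaH2PO4, 2-methyl-2-butene, t-BuOH/H2O) returns the route at acid 15, bypassing 13, 14 and step 9.

Second, step 11. Attack of the phenol on the crowded O-acylisourea may be slower than its O-to-N acyl shift to the N-acylurea, and acylation may spread to the chelated 2-hydroxyl. The fallback replaces in-situ carbodiimide activation by a discrete, small acyl donor that cannot rearrange.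
- It sets out from acid 15, which is treated with cyanuric fluoride and pyridine in CH2Cl2 to give the isolable 2,4-dimethoxy-6-[(2-propyl-1,3-dioxolan-2-yl)methyl]benzoyl fluoride F6 under non-acidic conditions.
- F6 is then combined with phenol 17 and K2CO3 in MeCN, where the more acidic, non-chelated 4-phenoxide should be acylated, coming back to the route at 18.

Third, step 3. In carbonate/methanol the β-alkoxy aldehyde may undergo base-induced opening of the dioxolane by β-elimination, or self-aldol condensation, before homologation. The fallback uses a phosphorus ylide olefination and a carbenoid rearrangement in place of the diazophosphonate.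
- It sets out from aldehyde 3, which with CBr4, PPh3 and Et3N in CH2Cl2 at 0 °C (Corey–Fuchs olefination) should give 2-(3,3-dibromoprop-2-en-1-yl)-2-propyl-1,3-dioxolane F7.
- Treatment of F7 with n-BuLi (2.2 equiv) in THF at −78 °C should give lithium acetylide 6 directly by Fritsch–Buttenberg–Wiechell rearrangement.
- Acetylide 6 is trapped in the same flask with benzyl chloroformate 5, coming back to the route at ynoate 7 and bypassing 4.

**Further compounds**
F1 | step 7 | 4-(2-propyl-1,3-dioxolan-2-yl)but-2-ynal | CCCC1(CC#CC=O)OCCO1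
F2 | step 7 | 6,6-dimethoxy-2-[(2-propyl-1,3-dioxolan-2-yl)methyl]-4-(trimethylsilyloxy)cyclohexa-1,4-diene-1-carbaldehyde | CCCC1(CC2=C(C=O)C(OC)(OC)C=C(O[Si](C)(C)C)C2)OCCO1
F3 | step 7 | 2-methoxy-6-[(2-propyl-1,3-dioxolan-2-yl)methyl]-4-(trimethylsilyloxy)benzaldehyde | CCCC1(Cc2cc(O[Si](C)(C)C)cc(OC)c2C=O)OCCO1
F4 | step 7 | 4-hydroxy-2-methoxy-6-[(2-propyl-1,3-dioxolan-2-yl)methyl]benzaldehyde | CCCC1(Cc2cc(O)cc(OC)c2C=O)OCCO1
F5 | step 7 | 2,4-dimethoxy-6-[(2-propyl-1,3-dioxolan-2-yl)methyl]benzaldehyde | CCCC1(Cc2cc(OC)cc(OC)c2C=O)OCCO1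
F6 | step 11 | 2,4-dimethoxy-6-[(2-propyl-1,3-dioxolan-2-yl)methyl]benzoyl fluoride | CCCC1(Cc2cc(OC)cc(OC)c2C(F)=O)OCCO1
F7 | step 3 | 2-(3,3-dibromoprop-2-en-1-yl)-2-propyl-1,3-dioxolane | CCCC1(CC=C(Br)Br)OCCO1
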